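**Assumption:** The route is written for the catalyst pseudoenantiomer that gives the (7R) alcohol in step 8. 2-Methyl-4H-pyran-4-one (10) is taken to be a catalogue compound.

Atom labels C1–C7a follow the cyclopenta[c]pyran numbering of the target (C5 carries CO2Me, C6 the enone, C7 the carbinol).

## Retrosynthetic overview

1. Target ⇒ ene-dione 15 by closing the C7–C7a bond in an enantioselective vinylogous Baylis–Hillman-type aldol; the cyclopentene ring is formed last and C7 is set here.
2. 15 ⇒ furan 13: the furan is a masked (Z)-ene-1,4-dione and is opened with singlet oxygen, which delivers the acetyl group and the side-chain ketone cis to each other.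
3. 13 ⇒ diazo ester 9 + pyranthione 11: the C5=C4a bond is made by carbenoid/thione coupling and sulfur extrusion; the pyran ring is brought in preformed.
4. 9 ⇒ furylacetate 5 + (E)-non-2-enal: iminium-catalysed Friedel–Crafts alkylation sets the side-chain stereocentre, then decarbonylation (CH2CHO → CH3) and diazo transfer.
5. 5 ⇒ furfuryl alcohol + trimethyl orthoacetate (Johnson–Claisen). Ring order: furan (temporary, from 1) → pyran (attached in step 6) → cyclopentene (step 8).

## Route

Step 1
Reactants: 1 furan-2-ylmethanol (furfuryl alcohol); 2 trimethyl orthoacetate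
Product: 5 methyl 2-(2-methylfuran-3-yl)acetate, via furfuryl ketene acetal 3 (not isolated), via methylidene dihydrofuran ester 4 (not isolated)
Conditions: 2 (6 equiv), propionic acid (10 mol %), o-xylene, pressure tube, 150 °C
Reagents that add atoms: none
Why: Johnson–Claisen (orthoester Claisen) rearrangement in its known furfuryl form, in which acid-catalysed exchange gives the ketene acetal, a [3,3]-shift across the furan C2–C3 bond forms the C–C bond at C3 and a re-aromatising hydrogen shift turns the former CH2O carbon into the 2-methyl group; no stereocentre is formed.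

Step 2
Reactants: 5 methyl 2-(2-methylfuran-3-yl)acetate; 6 (E)-non-2-enal
Product: 7 methyl 2-{2-methyl-5-[(3R)-1-oxononan-3-yl]furan-3-yl}acetate
Conditions: (2S,5S)-5-benzyl-2-tert-butyl-3-methylimidazolidin-4-one·TFA (20 mol %), 6 (2 equiv), CHCl3, −30 °C
Reagents that add atoms: none
Why: Iminium-ion organocatalytic Friedel–Crafts alkylation (MacMillan imidazolidinone), in which the only free α-position of the 2,3-dialkylfuran (C5) adds to the β-carbon of the (E)-iminium ion on the face opposite the benzyl group (Re face of Cβ for an alkyl enal), the same sense as in the established indole, pyrrole and 2-methylfuran additions, giving the (3R) centre.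

Step 3
Reactants: 7 methyl 2-{2-methyl-5-[(3R)-1-oxononan-3-yl]furan-3-yl}acetate
Product: 8 methyl 2-{2-methyl-5-[(2S)-octan-2-yl]furan-3-yl}acetate
Conditions: [RhCl(cod)]2 (2.5 mol %), dppp (5 mol %), diglyme, 162 °C, N2 sweep
Reagents that add atoms: none
Why: Tsuji–Wilkinson-type rhodium-catalysed decarbonylation (aldehyde C–H insertion, CO de-insertion, reductive elimination) converts CH2CHO into CH3 without touching the β-stereocentre, whose descriptor changes from R to S only because the group priorities change.

Step 4
Reactants: 8 methyl 2-{2-methyl-5-[(2S)-octan-2-yl]furan-3-yl}acetate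
Product: 9 methyl 2-diazo-2-{2-methyl-5-[(2S)-octan-2-yl]furan-3-yl}acetate
Conditions: p-ABSA (1.3 equiv), DBU (1.5 equiv), MeCN, 0 °C to rt
Reagents that add atoms: 4-acetamidobenzenesulfonyl azide (p-ABSA), CC(=O)Nc1ccc(cc1)S(=O)(=O)N=[N+]=[N-]
Why: Regitz diazo transfer to the DBU-generated enolate of a heteroarylacetic ester is routine and leaves the remote stereocentre untouched.

Step 5
Reactants: 10 2-methyl-4H-pyran-4-one
Product: 11 2-methyl-4H-pyran-4-thione
Conditions: Lawesson's reagent (0.55 equiv), toluene, 80 °C
Reagents that add atoms: Lawesson's reagent, COc1ccc(cc1)P1(=S)SP(=S)(S1)c1ccc(OC)cc1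
Why: Thionation of the vinylogous-ester carbonyl with Lawesson's reagent (Wittig-like O/S exchange) is well established for 4-pyranones.

Step 6
Reactants: 9 methyl 2-diazo-2-{2-methyl-5-[(2S)-octan-2-yl]furan-3-yl}acetate; 11 2-methyl-4H-pyran-4-thione
Product: 13 methyl 2-(2-methyl-4H-pyran-4-ylidene)-2-{2-methyl-5-[(2S)-octan-2-yl]furan-3-yl}acetate, via spiro thiirane 12 (not isolated)
Conditions: Rh2(OAc)4 (1 mol %), 11 (1.2 equiv), CH2Cl2, rt, slow addition of 9; then PPh3 (1.2 equiv), rt
Reagents that add atoms: none
Why: Barton–Kellogg-type olefination (Schönberg reaction in its rhodium-carbenoid form), in which the donor/acceptor carbenoid is captured by the nucleophilic thione sulfur, the thiocarbonyl ylide closes to the thiirane and phosphine-mediated sulfur extrusion forms the tetrasubstituted C5=C4a bond specifically at pyran C4, so addition at the unsubstituted pyran α-position cannot compete; the E/Z mixture about the new bond is inconsequential.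

Step 7
Reactants: 13 methyl 2-(2-methyl-4H-pyran-4-ylidene)-2-{2-methyl-5-[(2S)-octan-2-yl]furan-3-yl}acetate
Product: 15 methyl (3Z,6S)-3-acetyl-6-methyl-2-(2-methyl-4H-pyran-4-ylidene)-5-oxododec-3-enoate, via furan endoperoxide 14 (not isolated)
Conditions: O2, methylene blue (1 mol %), red LED (about 660 nm), CH2Cl2, −78 °C; then Me2S (3 equiv), −78 to 0 °C
Reagents that add atoms: dioxygen, O=O
Why: Singlet-oxygen [4+2] cycloaddition to the trialkyl-type furan (much faster than attack on the push–pull pyranylidene, which red light does not excite) and Me2S reduction of the endoperoxide is the standard furan to (Z)-ene-1,4-dione unmasking, and it places the acetyl group and the side-chain ketone cis, which is the geometry of the target's exocyclic enone.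

Step 8
Reactants: 15 methyl (3Z,6S)-3-acetyl-6-methyl-2-(2-methyl-4H-pyran-4-ylidene)-5-oxododec-3-enoate
Product: 16 methyl (6Z,7R)-7-hydroxy-3,7-dimethyl-6-[(3S)-3-methyl-2-oxononylidene]-6,7-dihydrocyclopenta[c]pyran-5-carboxylate
Conditions: β-isocupreidine or α-isocupreine (15 mol %, whichever gives 7R), CH2Cl2, −20 °C
Reagents that add atoms: none
Why: Proposed new method: an enantioselective vinylogous Morita–Baylis–Hillman cyclisation in which the quinuclidine nitrogen adds reversibly to the unhindered, acceptor-activated C1–H carbon of the pyranylidene (not to the methyl-bearing C3, which fixes the regiochemistry), the resulting dienolate attacks the phenol-hydrogen-bonded acetyl carbonyl through its γ-carbon C7a in a 5-exo aldol that forms the cyclopentene ring and sets C7 under catalyst control, and E1cB loss of the amine restores C1=C7a; the closest known reactions are amine-catalysed Baylis–Hillman reactions of chromones and 4-pyranones at C3 and asymmetric Baylis–Hillman reactions with these cinchona catalysts, neither shown for a 4-alkylidene-4H-pyran donor or an intramolecular ketone acceptor.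

The minor enantiomer from step 2 ends as a diastereomer of 16 and is removed in the final chromatography.

## Compound list

1 | furan-2-ylmethanol (furfuryl alcohol) | OCc1ccco1 | starting material
2 | trimethyl orthoacetate | CC(OC)(OC)OC | starting material
3 | 2-{[(1-methoxyethenyl)oxy]methyl}furan | C=C(OC)OCc1ccco1 | intermediate
4 | methyl 2-(2-methylidene-2,3-dihydrofuran-3-yl)acetate (racemic) | C=C1OC=CC1CC(=O)OC | intermediate
5 | methyl 2-(2-methylfuran-3-yl)acetate | COC(=O)Cc1ccoc1C | intermediate
6 | (E)-non-2-enal | CCCCCC/C=C/C=O | starting material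
7 | methyl 2-{2-methyl-5-[(3R)-1-oxononan-3-yl]furan-3-yl}acetate | CCCCCC[C@H](CC=O)c1cc(CC(=O)OC)c(C)o1 | intermediate
8 | methyl 2-{2-methyl-5-[(2S)-octan-2-yl]furan-3-yl}acetate | CCCCCC[C@H](C)c1cc(CC(=O)OC)c(C)o1 | intermediate
9 | methyl 2-diazo-2-{2-methyl-5-[(2S)-octan-2-yl]furan-3-yl}acetate | CCCCCC[C@H](C)c1cc(C(=[N+]=[N-])C(=O)OC)c(C)o1 | intermediate
10 | 2-methyl-4H-pyran-4-one | CC1=CC(=O)C=CO1 | starting material
11 | 2-methyl-4H-pyran-4-thione | CC1=CC(=S)C=CO1 | intermediate
12 | methyl 5-methyl-2-{2-methyl-5-[(2S)-octan-2-yl]furan-3-yl}-6-oxa-1-thiaspiro[2.5]octa-4,7-diene-2-carboxylate (diastereomer mixture) | CCCCCC[C@H](C)c1cc(c(C)o1)C1(C(=O)OC)SC12C=COC(C)=C2 | intermediate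
13 | methyl 2-(2-methyl-4H-pyran-4-ylidene)-2-{2-methyl-5-[(2S)-octan-2-yl]furan-3-yl}acetate (E/Z mixture at the exocyclic bond) | CCCCCC[C@H](C)c1cc(c(C)o1)C(C(=O)OC)=C1C=COC(C)=C1 | intermediate
14 | methyl 2-{1-methyl-4-[(2S)-octan-2-yl]-2,3,7-trioxabicyclo[2.2.1]hept-5-en-6-yl}-2-(2-methyl-4H-pyran-4-ylidene)acetate (diastereomer mixture) | CCCCCC[C@H](C)C12OOC(C)(O1)C(=C2)C(C(=O)OC)=C1C=COC(C)=C1 | intermediate
15 | methyl (3Z,6S)-3-acetyl-6-methyl-2-(2-methyl-4H-pyran-4-ylidene)-5-oxododec-3-enoate | CCCCCC[C@H](C)C(=O)/C=C(\C(C)=O)C(C(=O)OC)=C1C=COC(C)=C1 | intermediate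
16 | methyl (6Z,7R)-7-hydroxy-3,7-dimethyl-6-[(3S)-3-methyl-2-oxononylidene]-6,7-dihydrocyclopenta[c]pyran-5-carboxylate | CCCCCC[C@H](C)C(=O)/C=C1/C(C(=O)OC)=C2C=C(C)OC=C2[C@]1(C)O | target

## Step count and risks

Total steps: 8. Longest linear sequence: 7 (steps 1–4, 6–8); step 5 is a one-step side branch.

The three steps most likely to fail:

(a) The new cyclisation (step 8). The risks are amine addition at other acceptor sites, a racemic acid-type background closure through C4, and Z to E isomerisation of the ene-dione. The fallback uses known chemistry and sets out from 15: the activation is switched from the pyran to the ketone by using the chiral phosphoric acid TRIP (10 mol %, of the sense that gives the (7R) alcohol) in toluene at 0 °C. This is an acid-catalysed intramolecular Prins/Friedel–Crafts-type aldol of an enol-ether carbon onto a ketone, an established manifold for chiral Brønsted acids. It comes back directly at 16 and makes no new compound (entry F0). Because the side-chain centre is already fixed, the two C7 epimers are diastereomers and can be separated by preparative HPLC whatever the selectivity.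

(b) The furan unmasking (step 7). The risk is singlet oxygen attacking the electron-rich pyranylidene. The fallback sets out from 13 and masks the pyranylidene as a pyrylium ion. HBF4 (1.0 equiv, ether solution) in CH2Cl2 at −40 °C protonates the exocyclic carbon, by far the most basic site, to give 4-{2-methoxy-1-{2-methyl-5-[(2S)-octan-2-yl]furan-3-yl}-2-oxoethyl}-2-methylpyrylium tetrafluoroborate F1, which is inert to oxidants. Photooxygenation and Me2S reduction as in step 7 then give 4-[(3Z,6S)-3-acetyl-1-methoxy-6-methyl-1,5-dioxododec-3-en-2-yl]-2-methylpyrylium tetrafluoroborate F2. Cold aqueous NaHCO3 removes the acidic C5 proton and the route is rejoined at 15.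

(c) The carbenoid/thione olefination (step 6). The risks are sulfur poisoning of Rh2(OAc)4 and carbenoid side reactions with the furan or with product 13. The fallback sets out from 8 and bypasses 9, 11 and 12 by an aldol–dehydration. The ester enolate of 8 (LiN(SiMe3)2, CeCl3, THF, −78 °C) is added to the carbonyl of 10 to give methyl 2-(4-hydroxy-2-methyl-4H-pyran-4-yl)-2-{2-methyl-5-[(2S)-octan-2-yl]furan-3-yl}acetate F3, which loses water with catalytic TFA and rejoins the route at 13. This is held as the fallback and not the main route because enolate addition at the unsubstituted pyranone α-position may compete.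

Further compounds
F0 | step 8 | none | none
F1 | step 7 | 4-{2-methoxy-1-{2-methyl-5-[(2S)-octan-2-yl]furan-3-yl}-2-oxoethyl}-2-methylpyrylium tetrafluoroborate | CCCCCC[C@H](C)c1cc(c(C)o1)C(C(=O)OC)c1cc(C)[o+]cc1.F[B-](F)(F)F
F2 | step 7 | 4-[(3Z,6S)-3-acetyl-1-methoxy-6-methyl-1,5-dioxododec-3-en-2-yl]-2-methylpyrylium tetrafluoroborate | CCCCCC[C@H](C)C(=O)/C=C(\C(C)=O)C(C(=O)OC)c1cc(C)[o+]cc1.F[B-](F)(F)F
F3 | step 6 | methyl 2-(4-hydroxy-2-methyl-4H-pyran-4-yl)-2-{2-methyl-5-[(2S)-octan-2-yl]furan-3-yl}acetate | CCCCCC[C@H](C)c1cc(c(C)o1)C(C(=O)OC)C1(O)C=COC(C)=C1
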